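Readings and results were computed from invented constants.

Late in the north-east run the substrate was still falling, but each remaining part of it was being used more slowly than at the start, and I began with that easing.

- north-east: substrate 0.10 M; reagent 2.6 equiv; free catalyst 5 mol%; run made earlier
- flask: substrate 0.10 M; reagent 1.30 equiv; free catalyst 5 mol%

north-east run (percent of the substrate charged)

| time / h | product / % | substrate / % |
|---|---|---|
| 6.00 | 10.9 | 88.9 |
| 12.0 | 20.3 | 80.5 |
| 15.0 | 22.4 | 77.1 |
| 25.0 | 32.3 | 66.8 |
| 30.0 | 38.3 | 63.6 |

(scatter of a reading: 0.5 percentage points)

1. factor on the rate of making product when 20 % of the substrate are converted if reagent is charged twice over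
2. factor on the rate when 20 % of the substrate are converted if free catalyst is charged at 25 mol% instead

- no earlier run changes the charge of free catalyst; that part of a forecast is a guess
- no earlier run changes the charge of reagent; that part of a forecast is a guess

Over the first 6.00 h the substrate's first-order constant was 0.0196 h⁻¹. The late constant, the pseudo-first-order constant of the substrate over the last stretch of a run, read 0.0128 h⁻¹ between 15.0 h and 30.0 h. The late constant was thus 0.654 of the first one.

My first suspect was reagent use, but the reagent between those stretches fell only to 0.902 of its earlier amount, and that is less of a fall than the constant showed, even at first order in reagent. The reagent order stayed open in this run, so I put the reagent factor between 1 and 2.2, as a guess.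

I then supposed that working catalyst was lost with time. On that supposition a charge of 25 mol% reaches 20 % conversion sooner, before that loss, which gave an upper figure of 7.64. But the north-east run passed 20 % near 12.0 h, where the constant from 6.00 h to 15.0 h was still 0.0158 h⁻¹, above the late one, and that lowered my figure to 6.20. A worse doubt remained: a loss tied to conversion would leave plain 5.00, and this run could not separate the two. I committed to 6.20.

The forecast gave 2 and 4.5, with the words “This single run cannot show the reagent or catalyst orders”.

    catalyst intermediate A → catalyst intermediate B (k = 0.390 min⁻¹)
    substrate + free catalyst ⇌ catalyst intermediate A (K = 120 M⁻¹, k = 0.0860 M⁻¹ min⁻¹)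
    free catalyst ⇌ dormant form (K = 0.870, k = 0.00130 min⁻¹)
    catalyst intermediate C → free catalyst + product (k = 0.720 min⁻¹)
    reagent + catalyst intermediate B ⇌ catalyst intermediate C (K = 6.90 M⁻¹, k = 4.20 M⁻¹ min⁻¹)

The flask gave 1.01 and 7.29, the second below my upper figure of 7.64 and above my 6.20, and the late constant, carried on from 35.5 % substrate at 3.00 d, reckons 14.1 % at 6.00 d against 13.3 % in this flask with its 1.30 equiv of reagent. At 6.00 d in this flask the step of substrate with free catalyst, taken by itself and both ways together, relaxed with a half-life of 0.230 d, far longer than the 0.0146 h of the step of reagent with catalyst intermediate B, and free catalyst, the resting state of the round, stood at 53.0 % while the dormant form held 46.1 % of the catalyst.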